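## Structural features

The target is a germacra-1(10),4-dien-12,6-olide: a ten-membered carbocycle (C1–C10) cis-fused across C6–C7 to an α-methylene-γ-butyrolactone (O6–C12(=O)–C11(=C13)–C7). Four contiguous oxygenated stereocentres sit on one arc of the ring: C6 (S, lactone oxygen), C7 (S, tertiary hydroxyl, fully substituted), C8 (S, secondary hydroxyl) and C9 (R, angelate). The rest of the ring carries two trisubstituted alkenes, C4=C5 (E, methyl on C4) and C1=C10 (Z, methyl on C10), joined by the saturated C2–C3 link. Fragile elements are the exo-methylene lactone (a Michael acceptor), the angelate (Z to E isomerisation, 1,2-shift to O8), the 1,5-diene in a medium ring (transannular cyclisation in acid, Cope rearrangement on heating) and the two allylic C–O bonds at C6 and C9. The real difficulty is twofold: the fully substituted carbinol C7 inside an all-oxygenated tetrad, and closure of a strained ten-membered ring holding one E and one Z trisubstituted alkene. An atom-by-atom comparison of the stereodescriptors shows that C6, C7, C8 and C9 are arranged exactly as C2, C3, C4 and C5 of D-galactose, with C11 on C7 in the place of H-3 and cis to O6. The key step uses this: the lactone ring (O6, C12, C11, C7, C6) is closed by forming C7–C11 through insertion of a carbene tethered to O6 (galactose O2) into C7–H (galactose C3–H) with retention. The phosphoryl group that travels with the carbene is the latent C13 methylene.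

## Logic of the disconnections

34 back to 33: the two C–O bonds of the ketal on O7/O8 are cut last. O7 must stay blocked as long as C11 carries phosphorus, because a free β-alkoxide would collapse by Horner–Wadsworth–Emmons-type elimination, and O8 must stay blocked while O9 is acylated. The demand is a ketal cleavage mild enough for the diene, the angelate and the methylene lactone.

33 back to 32: the C11=C13 bond is cut. The Michael acceptor therefore appears only after every basic or nucleophilic step, and C11 becomes a phosphonate-stabilised carbon whose anion also shields the lactone carbonyl. The forward step must work with carbonate base in the presence of the angelate.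

32 back to 29 and 30: the ester C–O bond at O9 is cut. The angelate would not survive amide bases or hydride, so it follows ring closure and desulfonylation. The demand is acylation of a hindered allylic alcohol without Z to E isomerisation.

29 back to 28 and 27 (O9–Si and C2–S), then 27 back to 26: the C2–C3 bond is cut. It is the only sp3–sp3 bond of the ring and lies between two allyl units, so C2 can carry a sulfonyl-stabilised carbanion and C3 an allylic bromide. The sulfone is placed on C2 and not on C3, because a C3 anion would be vinylogously β to the C6 acyloxy group and could eliminate it. The gain is an open chain in which both alkenes are already fixed. The demand is a ten-membered closure at high dilution, attack at the α-carbon, and later C–S cleavage without allylic transposition.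

26 back to 21 through 25, 24 and 22: these are functional-group changes at C3 (O to Br) and C2 (O to sulfonyl), made possible by three orthogonal oxygen protecting groups. Then 21 back to 17 and 19: the C1=C10 bond is cut. An α-silyloxy methyl ketone and an unstabilised ylide should give the Z-trisubstituted alkene, and C1 and C2 are removed. The demand is Z selectivity and survival of a β-alkoxy ylide.

17 back to 14 through 16 and 15: the C10–C14 bond is cut (methyl addition to an aldehyde, then oxidation). C10 returns to the primary carbinol carbon of the hexose.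

14 back to 9 and 10 through 13 and 12: after protecting-group steps the C4=C5 bond is cut. A formyl-stabilised ylide on a lactol gives the E-alkene and removes C3, C4 and C15. The chain closes back to a pyranose in which O9 is the ring oxygen and C5 the anomeric carbon. The demand is that the lactol exposes its aldehyde and that the freed O9 does not add back to the enal.

9 back to 8: the anomeric O–CH2Ph bond is cut. A benzyl glycoside is chosen in place of a simple alkyl glycoside because it is removed by hydrogenolysis, without acid, at the one stage where the molecule has no alkene; ketal, silyl ether and lactone are untouched.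

8 back to 7: the C7–C11 bond is cut (key step). The lactone ring opens to a diazo ester on O2, and the fully substituted C7 returns to a plain C3–H of the sugar. The demand is insertion at C3–H with retention and not at the anomeric C–H or the benzyl group.

7 back to 1 through 6, 4 with 5, 3 and 2: dinitrogen transfer, the ester bond at O2, and protecting-group steps. The 3,4-ketal leaves only O2 and O6 free, and the primary O6 takes a triethylsilyl group that can later be removed beside tert-butyldimethylsilyl ethers. The glycosidic bond of 2 leads back to 1.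

## Other disconnections considered

Alternative 1: The cut is C5–C6 together with the C4–methyl bond, across an alkyne. Forward, Ni(cod)2 with 1,3-dimesitylimidazol-2-ylidene and ZnMe2 would turn the acyclic aldehyde–alkyne A1 into the ten-membered allylic alcohol A2 by oxidative cyclisation to an oxanickelacycle, methyl transfer from zinc and reductive elimination.
- In its favour: one operation closes the ring, fixes the E geometry of C4=C5 by syn addition and creates the C6 carbinol; the aldehyde on the quaternary C7 cannot enolise.
- Against it here: the C6 configuration rests on induction from C7 in a strained medium-ring transition state and is hard to predict; ZnMe2 can add directly to the aldehyde; C7–C9 must be built without a chiral-pool template; C11–C13 arrives as a protected allylic alcohol that still needs oxidation and lactonisation.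
- Comparison: on structure the chosen plan is stronger, since all four stereocentres come from galactose and C7 is set by retention. On mechanism the alternative is the better plan for the ring closure itself, because it is catalytic, needs no sulfone to be put on and taken off, and sets geometry and a stereocentre at once. On step economy the two should be about equal: the alternative has a shorter endgame but a longer route to A1.

Alternative 2: The cut is the pair of σ bonds C1–C10 and C4–C5 of a hidden cyclobutane. Forward, irradiation at about 350 nm would join the cyclohexenone A3 and 1-methylcyclobutene A4 to the cis,anti,cis photoadduct A5. Later thermolysis of its bicyclo[2.2.0]hexane unit would break the other two cyclobutane bonds and open out the 1,5-diene.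
- In its favour: there is no macrocyclisation at all; the ring expansion is unimolecular; C6–C8 are set on a six-membered ring, where stereocontrol is most reliable.
- Against it here: regiochemistry and facial selectivity of the [2+2] addition on a crowded enone are uncertain; which alkene emerges Z and which E depends on the ring-fusion stereochemistry; at thermolysis temperature the diene can go on to a divinylcyclohexane by Cope rearrangement; the C9 ketone must still be reduced with control and the amide turned into the methylene lactone; A4 is volatile and must be prepared.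
- Comparison: on ring construction the alternative is the better plan, because it avoids the entropic cost of the chosen ten-membered alkylation. On structure the chosen plan is better, since C9 and the alkene geometries are fixed by separate, predictable steps. On step economy the two are about equal: A5 holds all ten ring carbons early, but many adjusting steps follow.

Alternative 3: The cut is C7–C8, with O8–C13 joined in the precursor. Forward, KN(SiMe3)2 would enolise the C9 ketone of the thirteen-membered ether A6 toward C8, and a [2,3]-Wittig shift would contract the ring to the ten-membered ketol A7, forming C7–C8 and the C11=C13 acrylate.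
- In its favour: the large ring is closed first as a less strained ether; the contraction makes a C–C bond, two stereocentres and the exo-methylene unit at the correct oxidation level in one concerted step, so no phosphonate and no formaldehyde step are needed. In these respects the alternative is better than the chosen plan.
- Against it here: C7 and C8 depend on enolate geometry and on a tetrasubstituted silyl enol ether inside a macrocycle; a [1,2]-shift and β-elimination of the α-alkoxy ketone compete; C6 arrives epimeric and must be inverted; the C9 ketone must still be reduced; A6 itself needs both trisubstituted alkenes and a macro-etherification.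
- Comparison: on mechanism the two key steps are equal, both being concerted with a defined stereochemical course. On structure the chosen plan is better, since C7 comes by retention at an existing centre. On step economy the alternative would be better if A6 were readily accessible.

Key step: step 6

Assumption: 5, 10, 18 and 30 are purchased; C11 (steps 6–23), the anomeric carbon of 9, C10 of 16 and C2 of 27 are uncontrolled centres that are erased later, so their SMILES carry no descriptor.

## Route

Step 1
Reactants: 1 D-galactose
Product: 2 benzyl α-D-galactopyranoside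
Conditions: BnOH (solvent), HCl (cat.), 60 °C; α-anomer crystallised
Reagents that add atoms: benzyl alcohol OCc1ccccc1
Why: Fischer glycosidation under thermodynamic control; the anomeric effect favours the axial α-pyranoside, which places H1 trans to O2 for the later insertion.

Step 2
Reactants: 2 benzyl α-D-galactopyranoside
Product: 3 benzyl 3,4-O-isopropylidene-α-D-galactopyranoside
Conditions: Me2C(OMe)2, TsOH·H2O (cat.), acetone, rt; then aq. AcOH (brief), Et3N
Reagents that add atoms: 2,2-dimethoxypropane COC(C)(C)OC
Why: Acid-catalysed transketalisation; the cis-3,4-diol closes the five-membered dioxolane under thermodynamic control and the brief aqueous acid removes the labile mixed ketal on O6, leaving O2 and O6 free.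

Step 3
Reactants: 3 benzyl 3,4-O-isopropylidene-α-D-galactopyranoside
Product: 4 benzyl 3,4-O-isopropylidene-6-O-triethylsilyl-α-D-galactopyranoside
Conditions: Et3SiCl (1.05 equiv), imidazole, CH2Cl2, −40 to −20 °C
Reagents that add atoms: chlorotriethylsilane CC[Si](CC)(CC)Cl
Why: Selective silylation of the primary hydroxyl over the hindered secondary O2–H; triethylsilyl is chosen so that it can later be removed beside tert-butyldimethylsilyl ethers.

Step 4
Reactants: 4 benzyl 3,4-O-isopropylidene-6-O-triethylsilyl-α-D-galactopyranoside; 5 diethylphosphonoacetic acid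
Product: 6 2-O-(diethoxyphosphorylacetyl) ester of 4
Conditions: DCC, DMAP (cat.), CH2Cl2, 0 °C to rt
Reagents that add atoms: none
Why: Carbodiimide (Steglich) esterification of the only free hydroxyl; no stereocentre is touched.

Step 5
Reactants: 6 2-O-(diethoxyphosphorylacetyl) ester
Product: 7 2-O-[diazo(diethoxyphosphoryl)acetyl] ester (key-step precursor)
Conditions: 4-AcNHC6H4SO2N3, DBU, MeCN, 0 °C to rt
Reagents that add atoms: 4-acetamidobenzenesulfonyl azide CC(=O)Nc1ccc(cc1)S(=O)(=O)N=[N+]=[N-]
Why: Regitz diazo transfer to the phosphonate/ester-activated methylene; the sulfonamide by-product is removed by filtration and washing.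

Step 6
Reactants: 7 2-O-[diazo(diethoxyphosphoryl)acetyl] ester
Product: 8 cis-fused C3-branched γ-lactone phosphonate
Conditions: Rh2(OAc)4 (2 mol%), ClCH2CH2Cl, 80 °C, slow addition to 0.01 M
Reagents that add atoms: none
Why: Rh2(OAc)4 takes up the diazo carbon with loss of N2 to give an electrophilic dirhodium carbenoid flanked by ester and phosphoryl groups. The carbenoid carbon and the C3–H bond (target C7–H) pass through a concerted three-centre, hydride-transfer-like transition state on one face, so the new C7–C11 bond takes the place of the hydrogen (retention). The closest known reaction type is the dirhodium-catalysed intramolecular 1,5 C–H insertion of diazoacetates and diazophosphonoacetates next to an ether oxygen to give γ-lactones, including 2-O-diazoacyl pyranosides. The one ring formed is the γ-lactone O2–C12–C11–C3–C2; it closes by C–C bond formation through a five-membered (1,5) cyclic transition state and is cis-fused because the tether on equatorial O2 is syn to the axial H3. The one new controlled stereocentre, the fully substituted C3 (target C7), is set by the substrate: retention at an existing D-galacto centre, while C11 forms without control and is erased in step 24. The step needs C3–H to win over the anomeric C1–H, the benzylic OCH2, C4–H (1,6) and ylide formation at O1 or O3. C3–H is tertiary and activated by the ketal oxygen O3, whereas H1 of the α-glycoside is equatorial and trans to O2 (reachable only through a strained trans-fused transition state) and has no ring-oxygen lone pair antiperiplanar to it. Slow addition at high dilution suppresses carbene dimerisation, and Rh2(O2CCMe3)4 is the first catalyst variation if ylide-derived products appear.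

Step 7
Reactants: 8 cis-fused C3-branched γ-lactone phosphonate
Product: 9 lactol (free anomeric hydroxyl)
Conditions: H2 (1 atm), Pd(OH)2/C, EtOAc, rt
Reagents that add atoms: none
Why: Hydrogenolysis of the benzyl glycoside at the only stage without an alkene; the ketal, the triethylsilyl ether (stable in a non-alcoholic solvent), the lactone and the phosphonate are inert.

Step 8
Reactants: 9 lactol; 10 2-(triphenylphosphoranylidene)propanal
Product: 12 (E)-allylic alcohol diol, via enal 11 (not isolated)
Conditions: PhMe, 90 °C; then MeOH, CeCl3·7H2O, NaBH4, −20 °C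
Reagents that add atoms: none
Why: Wittig olefination of the open-chain aldehyde tautomer with a formyl-stabilised ylide gives the E-trisubstituted enal (C6 trans to C3) and frees O9–H. Immediate Luche 1,2-reduction removes the enal before O9–H can add back to it, and NaBH4 does not touch the lactone.

Step 9
Reactants: 12 (E)-allylic alcohol diol
Product: 13 3,9-bis(tert-butyldimethylsilyl) ether
Conditions: tBuMe2SiOTf (2.5 equiv), 2,6-lutidine, CH2Cl2, −78 to 0 °C
Reagents that add atoms: tert-butyldimethylsilyl triflate CC(C)(C)[Si](C)(C)OS(=O)(=O)C(F)(F)F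
Why: Silyl triflate with a hindered base silylates both the primary allylic and the hindered secondary hydroxyl without disturbing the ketal or the triethylsilyl ether.

Step 10
Reactants: 13 3,9-bis(tert-butyldimethylsilyl) ether
Product: 14 C10 primary alcohol
Conditions: PPTS (cat.), MeOH/CH2Cl2, 0 °C
Reagents that add atoms: none
Why: Mild acid methanolysis removes the primary triethylsilyl ether much faster than the tert-butyldimethylsilyl ethers or the dioxolane.

Step 11
Reactants: 14 C10 primary alcohol
Product: 15 C10 aldehyde
Conditions: Dess–Martin periodinane, NaHCO3, CH2Cl2, 0 °C to rt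
Reagents that add atoms: none
Why: Dess–Martin oxidation under buffered, non-basic conditions keeps the α-silyloxy aldehyde from epimerising at C9 and leaves the acidic C11–H alone.

Step 12
Reactants: 15 C10 aldehyde
Product: 16 C10 methyl carbinol (both epimers)
Conditions: MeMgBr (3 equiv), THF, −78 °C; aq. NH4Cl
Reagents that add atoms: methylmagnesium bromide C[Mg]Br
Why: Grignard addition; the first equivalent deprotonates C11–H and the resulting phosphonate enolate shields the lactone carbonyl, so the aldehyde is the only electrophile. The new carbinol centre is oxidised in the next step and needs no control.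

Step 13
Reactants: 16 C10 methyl carbinol
Product: 17 C10 methyl ketone
Conditions: Dess–Martin periodinane, NaHCO3, CH2Cl2, rt
Reagents that add atoms: none
Why: Dess–Martin oxidation of the secondary alcohol to the α-silyloxy methyl ketone that the Z-selective olefination needs.

Step 14
Reactants: 18 1-[(2-bromoethoxy)methyl]-4-methoxybenzene
Product: 19 [2-(4-methoxybenzyloxy)ethyl]triphenylphosphonium bromide
Conditions: PPh3, MeCN, reflux
Reagents that add atoms: triphenylphosphine c1ccc(cc1)P(c1ccccc1)c1ccccc1
Why: SN2 quaternisation of triphenylphosphine by a primary bromide; the salt is purified by crystallisation.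

Step 15
Reactants: 17 C10 methyl ketone; 19 [2-(4-methoxybenzyloxy)ethyl]triphenylphosphonium bromide
Product: 21 Z-alkene PMB ether, via ylide 20 (not isolated)
Conditions: 19 (3 equiv), KN(SiMe3)2 (2.9 equiv), THF, −78 °C; then 17, −78 to 0 °C
Reagents that add atoms: none
Why: Lithium-free Wittig olefination of an α-oxygenated methyl ketone with an unstabilised ylide is kinetically controlled and places the ylide substituent cis to the oxygen-bearing carbon, giving the Z-trisubstituted C1=C10 alkene. One equivalent of ylide is consumed by C11–H, and the ylide is generated and used cold to limit loss of 4-methoxybenzyl oxide.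

Step 16
Reactants: 21 Z-alkene PMB ether
Product: 22 C2 allylic alcohol
Conditions: DDQ, CH2Cl2/pH 7 buffer, 0 °C
Reagents that add atoms: none
Why: Oxidative cleavage of the 4-methoxybenzyl ether by hydride abstraction and hydrolysis; silyl ethers, ketal and alkenes are not affected.

Step 17
Reactants: 22 C2 allylic alcohol
Product: 24 C2 allyl phenyl sulfone, via mesylate 23 (not isolated)
Conditions: MsCl, Et3N, CH2Cl2, −20 °C; then PhSO2Na, Bu4NI (cat.), DMF, rt
Reagents that add atoms: methanesulfonyl chloride CS(=O)(=O)Cl (atoms kept in 23 only); sodium benzenesulfinate [Na+].[O-]S(=O)c1ccccc1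
Why: Activation of the primary allylic alcohol and SN2 displacement by sulfinate at sulfur; attack at the fully substituted C10 (SN2′) is disfavoured, so position and Z geometry of the alkene are kept.

Step 18
Reactants: 24 C2 allyl phenyl sulfone
Product: 25 C3 allylic alcohol
Conditions: HF·pyridine, pyridine, THF, 0 °C to rt
Reagents that add atoms: none
Why: Buffered fluoride removes the unhindered primary allylic silyl ether selectively; the secondary silyl ether on O9, flanked by C8 and the fully substituted C10, and the ketal stay.

Step 19
Reactants: 25 C3 allylic alcohol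
Product: 26 C3 allylic bromide
Conditions: CBr4, PPh3, CH2Cl2, −20 °C
Reagents that add atoms: carbon tetrabromide BrC(Br)(Br)Br
Why: Appel bromination under neutral conditions converts the primary allylic alcohol with retention of the E alkene; the bromide is used at once.

Step 20
Reactants: 26 C3 allylic bromide
Product: 27 ten-membered sulfone (C2 epimers)
Conditions: LiN(SiMe3)2 (2.3 equiv), THF, −78 to 0 °C, slow addition of 26 to 2 mM
Reagents that add atoms: none
Why: The first equivalent of base forms the C11 phosphonate enolate (lactone shielded), the second the sulfonyl-stabilised allyl anion at C2, which displaces the C3 bromide intramolecularly at its α-carbon (10-membered SN2 closure, as in sulfone-based syntheses of germacrane and polyprenoid 1,5-dienes). Attack of C11 on C3 would need a trans-cyclohexene and is excluded, and the O9 silyl ether is too poor a leaving group for 1,4-elimination.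

Step 21
Reactants: 27 ten-membered sulfone
Product: 28 ten-membered diene (C2 methylene)
Conditions: LiN(SiMe3)2 (1.05 equiv), THF, −78 °C; then PdCl2(dppp) (5 mol%; dppp = Ph2P(CH2)3PPh2), LiBHEt3 (2.5 equiv), 0 °C
Reagents that add atoms: none
Why: Palladium-catalysed hydrogenolysis of an allylic sulfone with a borohydride delivers hydride to the less substituted allyl terminus (C2) and keeps position and geometry of C1=C10. Pre-forming the C11 enolate makes the lactone inert to hydride and makes its allylic carboxylate too poor a leaving group for palladium.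

Step 22
Reactants: 28 ten-membered diene
Product: 29 C9 alcohol
Conditions: Bu4NF, AcOH, THF, rt to 40 °C
Reagents that add atoms: none
Why: Fluoride cleavage of the remaining silyl ether; the acetic acid buffer prevents the liberated alkoxide from attacking the lactone.

Step 23
Reactants: 29 C9 alcohol; 30 angelic acid
Product: 32 C9 angelate, via mixed anhydride 31 (not isolated)
Conditions: 30, 2,4,6-Cl3C6H2COCl, Et3N, PhMe, rt; then 29, 80 °C
Reagents that add atoms: 2,4,6-trichlorobenzoyl chloride O=C(Cl)c1c(Cl)cc(Cl)cc1Cl (atoms kept in 31 only)
Why: Yamaguchi esterification through the mixed anhydride acylates the hindered allylic alcohol at the less hindered angeloyl carbonyl; leaving out a nucleophilic pyridine catalyst limits Z to E isomerisation to the tiglate. O7 and O8 are blocked, so O9 is the only free hydroxyl.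

Step 24
Reactants: 32 C9 angelate
Product: 33 α-methylene lactone ketal
Conditions: K2CO3, aq. HCHO (37%), THF, 0 °C to rt
Reagents that add atoms: formaldehyde C=O
Why: Horner–Wadsworth–Emmons olefination of the lactone phosphonate with formaldehyde gives the exo-methylene and makes C11 planar; the weak base is tolerated by the angelate and the ketal keeps O7 from attacking phosphorus.

Step 25
Reactants: 33 α-methylene lactone ketal
Product: 34 CNP0303917.1 (target)
Conditions: CF3CO2H/H2O (4:1), 0 °C, short contact; NaHCO3 quench
Reagents that add atoms: none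
Why: Acid-catalysed hydrolysis of the isopropylidene ketal frees the tertiary C7 and secondary C8 hydroxyls; low temperature and short contact are chosen to spare the 1,5-diene and to avoid O9 to O8 acyl shift.

## Compound list

1 | D-galactose (pyranose form, anomer mixture) | OC[C@H]1OC(O)[C@H](O)[C@@H](O)[C@H]1O | starting material
2 | benzyl α-D-galactopyranoside | OC[C@H]1O[C@H](OCc2ccccc2)[C@H](O)[C@@H](O)[C@H]1O | intermediate
3 | benzyl 3,4-O-isopropylidene-α-D-galactopyranoside | OC[C@H]1O[C@H](OCc3ccccc3)[C@H](O)[C@H]2OC(C)(C)O[C@@H]12 | intermediate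
4 | benzyl 3,4-O-isopropylidene-6-O-triethylsilyl-α-D-galactopyranoside | CC[Si](CC)(CC)OC[C@H]1O[C@H](OCc3ccccc3)[C@H](O)[C@H]2OC(C)(C)O[C@@H]12 | intermediate
5 | diethylphosphonoacetic acid | OC(=O)CP(=O)(OCC)OCC | starting material
6 | benzyl 2-O-[(diethoxyphosphoryl)acetyl]-3,4-O-isopropylidene-6-O-triethylsilyl-α-D-galactopyranoside | CC[Si](CC)(CC)OC[C@H]1O[C@H](OCc3ccccc3)[C@H](OC(=O)CP(=O)(OCC)OCC)[C@H]2OC(C)(C)O[C@@H]12 | intermediate
7 | benzyl 2-O-[diazo(diethoxyphosphoryl)acetyl]-3,4-O-isopropylidene-6-O-triethylsilyl-α-D-galactopyranoside | CC[Si](CC)(CC)OC[C@H]1O[C@H](OCc3ccccc3)[C@H](OC(=O)C(=[N+]=[N-])P(=O)(OCC)OCC)[C@H]2OC(C)(C)O[C@@H]12 | intermediate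
8 | benzyl 3-C-[carboxy(diethoxyphosphoryl)methyl]-3,4-O-isopropylidene-6-O-triethylsilyl-α-D-galactopyranoside 2-O-lactone (cis-fused γ-lactone; new C–C bond where H-3 stood; phosphonate carbon = target C11, epimer mixture) | CC[Si](CC)(CC)OC[C@H]1O[C@H](OCc5ccccc5)[C@@H]3OC(=O)C(P(=O)(OCC)OCC)[C@@]34OC(C)(C)O[C@@H]14 | intermediate
9 | lactol of 8 (anomeric benzyl replaced by OH, anomer mixture) | CC[Si](CC)(CC)OC[C@H]1OC(O)[C@@H]3OC(=O)C(P(=O)(OCC)OCC)[C@@]34OC(C)(C)O[C@@H]14 | intermediate
10 | 2-(triphenylphosphoranylidene)propanal | CC(C=O)=P(c1ccccc1)(c1ccccc1)c1ccccc1 | starting material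
11 | open-chain (E)-enal (target numbering): C3 aldehyde, 4-methyl, E-C4=C5, 6,12-lactone with diethoxyphosphoryl on C11, 7,8-O-isopropylidene, free 9-OH, 10-O-triethylsilyl; C6–C9 as in the target | O=C/C(C)=C/[C@@H]1OC(=O)C(P(=O)(OCC)OCC)[C@@]12OC(C)(C)O[C@H]2[C@H](O)CO[Si](CC)(CC)CC | intermediate
12 | diol: as 11 with C3 reduced to CH2OH | OC/C(C)=C/[C@@H]1OC(=O)C(P(=O)(OCC)OCC)[C@@]12OC(C)(C)O[C@H]2[C@H](O)CO[Si](CC)(CC)CC | intermediate
13 | 3,9-bis(tert-butyldimethylsilyl) ether of 12 | CC(C)(C)[Si](C)(C)OC/C(C)=C/[C@@H]1OC(=O)C(P(=O)(OCC)OCC)[C@@]12OC(C)(C)O[C@H]2[C@H](O[Si](C)(C)C(C)(C)C)CO[Si](CC)(CC)CC | intermediate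
14 | C10 primary alcohol (triethylsilyl removed from 13) | CC(C)(C)[Si](C)(C)OC/C(C)=C/[C@@H]1OC(=O)C(P(=O)(OCC)OCC)[C@@]12OC(C)(C)O[C@H]2[C@H](O[Si](C)(C)C(C)(C)C)CO | intermediate
15 | C10 aldehyde | CC(C)(C)[Si](C)(C)OC/C(C)=C/[C@@H]1OC(=O)C(P(=O)(OCC)OCC)[C@@]12OC(C)(C)O[C@H]2[C@H](O[Si](C)(C)C(C)(C)C)C=O | intermediate
16 | C10 methyl carbinol (both C10 epimers) | CC(C)(C)[Si](C)(C)OC/C(C)=C/[C@@H]1OC(=O)C(P(=O)(OCC)OCC)[C@@]12OC(C)(C)O[C@H]2[C@H](O[Si](C)(C)C(C)(C)C)C(C)O | intermediate
17 | C10 methyl ketone | CC(C)(C)[Si](C)(C)OC/C(C)=C/[C@@H]1OC(=O)C(P(=O)(OCC)OCC)[C@@]12OC(C)(C)O[C@H]2[C@H](O[Si](C)(C)C(C)(C)C)C(C)=O | intermediate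
18 | 1-[(2-bromoethoxy)methyl]-4-methoxybenzene | COc1ccc(COCCBr)cc1 | starting material
19 | [2-(4-methoxybenzyloxy)ethyl]triphenylphosphonium bromide | COc1ccc(COCC[P+](c2ccccc2)(c2ccccc2)c2ccccc2)cc1.[Br-] | intermediate
20 | [2-(4-methoxybenzyloxy)ethylidene]triphenylphosphorane | COc1ccc(COCC=P(c2ccccc2)(c2ccccc2)c2ccccc2)cc1 | intermediate
21 | open chain C3–C10 plus C1–C2: Z-C1=C10 (C2 cis to C9), C2 4-methoxybenzyl ether, C3 and O9 silyl ethers | CC(C)(C)[Si](C)(C)OC/C(C)=C/[C@@H]1OC(=O)C(P(=O)(OCC)OCC)[C@@]12OC(C)(C)O[C@H]2[C@H](O[Si](C)(C)C(C)(C)C)/C(C)=C\COCc1ccc(OC)cc1 | intermediate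
22 | C2 allylic alcohol | CC(C)(C)[Si](C)(C)OC/C(C)=C/[C@@H]1OC(=O)C(P(=O)(OCC)OCC)[C@@]12OC(C)(C)O[C@H]2[C@H](O[Si](C)(C)C(C)(C)C)/C(C)=C\CO | intermediate
23 | C2 allylic mesylate | CC(C)(C)[Si](C)(C)OC/C(C)=C/[C@@H]1OC(=O)C(P(=O)(OCC)OCC)[C@@]12OC(C)(C)O[C@H]2[C@H](O[Si](C)(C)C(C)(C)C)/C(C)=C\COS(C)(=O)=O | intermediate
24 | C2 allyl phenyl sulfone | CC(C)(C)[Si](C)(C)OC/C(C)=C/[C@@H]1OC(=O)C(P(=O)(OCC)OCC)[C@@]12OC(C)(C)O[C@H]2[C@H](O[Si](C)(C)C(C)(C)C)/C(C)=C\CS(=O)(=O)c1ccccc1 | intermediate
25 | C3 allylic alcohol with C2 sulfone | OC/C(C)=C/[C@@H]1OC(=O)C(P(=O)(OCC)OCC)[C@@]12OC(C)(C)O[C@H]2[C@H](O[Si](C)(C)C(C)(C)C)/C(C)=C\CS(=O)(=O)c1ccccc1 | intermediate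
26 | C3 allylic bromide with C2 sulfone | BrC/C(C)=C/[C@@H]1OC(=O)C(P(=O)(OCC)OCC)[C@@]12OC(C)(C)O[C@H]2[C@H](O[Si](C)(C)C(C)(C)C)/C(C)=C\CS(=O)(=O)c1ccccc1 | intermediate
27 | ten-membered ring: 2-phenylsulfonyl, 1(10)Z,4E-diene, 6,12-lactone with C11 phosphonate, 7,8-O-isopropylidene, 9-O-tert-butyldimethylsilyl | C3/C(C)=C/[C@@H]1OC(=O)C(P(=O)(OCC)OCC)[C@@]12OC(C)(C)O[C@H]2[C@H](O[Si](C)(C)C(C)(C)C)/C(C)=C\C3S(=O)(=O)c1ccccc1 | intermediate
28 | as 27 without the sulfonyl group (C2 methylene) | C3/C(C)=C/[C@@H]1OC(=O)C(P(=O)(OCC)OCC)[C@@]12OC(C)(C)O[C@H]2[C@H](O[Si](C)(C)C(C)(C)C)/C(C)=C\C3 | intermediate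
29 | as 28 with free 9-OH | C3/C(C)=C/[C@@H]1OC(=O)C(P(=O)(OCC)OCC)[C@@]12OC(C)(C)O[C@H]2[C@H](O)/C(C)=C\C3 | intermediate
30 | angelic acid, (Z)-2-methylbut-2-enoic acid | C/C=C(/C)C(O)=O | starting material
31 | angelic 2,4,6-trichlorobenzoic anhydride | C/C=C(/C)C(=O)OC(=O)c1c(Cl)cc(Cl)cc1Cl | intermediate
32 | 9-O-angeloyl derivative of 29 | C3/C(C)=C/[C@@H]1OC(=O)C(P(=O)(OCC)OCC)[C@@]12OC(C)(C)O[C@H]2[C@H](OC(=O)/C(C)=C\C)/C(C)=C\C3 | intermediate
33 | 7,8-O-isopropylidene derivative of the target (α-methylene lactone) | C3/C(C)=C/[C@@H]1OC(=O)C(=C)[C@@]12OC(C)(C)O[C@H]2[C@H](OC(=O)/C(C)=C\C)/C(C)=C\C3 | intermediate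
34 | CNP0303917.1, (6S,7S,8S,9R)-9-angeloyloxy-7,8-dihydroxygermacra-1(10)Z,4E,11(13)-trien-12,6-olide | C=C1C(=O)O[C@H]2/C=C(\C)CC/C=C(/C)[C@@H](OC(=O)/C(C)=C\C)[C@H](O)[C@@]12O | target

## Step count and least certain steps

Total step count: 25. Longest linear sequence: 24 (steps 1–13 and 15–25; step 14 is a one-step side branch).

Step 6 (key step). Most likely to go wrong is diversion of the carbenoid to the anomeric acetal: insertion into the equatorial C1–H, attack on O1 followed by a 1,2-shift of benzyl, or 1,7-insertion into the benzylic CH2. The acceptor/acceptor carbenoid is very electrophilic, and the wanted C3–H is axial and 1,3-diaxial to the anomeric substituent. Fallback: from 4, acylation with bromoacetyl bromide and pyridine gives the 2-O-bromoacetate F1. N,N′-Ditosylhydrazine and DBU turn it into the 2-O-diazoacetate F2. Its less electrophilic acceptor-only carbenoid, under Rh2(OAc)4 or dirhodium tetraacetamidate Rh2(NHCOCH3)4, should favour the five-membered insertion over ylide paths and give the phosphorus-free lactone F3. Phosphorus is then brought in by enolate chemistry: LiN(iPr)2 and ClP(O)(OEt)2 form the enol phosphate, and a second equivalent of LiN(iPr)2 induces the 1,3 O-to-C phosphoryl shift, which rejoins the route at 8.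

Step 15. Most likely to go wrong is loss of the alkoxide from the β-alkoxy ylide, enolisation of the hindered ketone, or erosion of Z selectivity, because the ketone is β-branched and the ylide is basic. Fallback: the Z alkene is made by ring closure instead. From 17, methylenation with Ph3P=CH2 gives the isopropenyl compound F4. HF·pyridine frees the C3 allylic alcohol F5, and CBr4/PPh3 gives the bromide F6. After pre-deprotonation of C11–H with LiN(SiMe3)2, allylmagnesium bromide with catalytic Li2CuCl4 forms C2–C3 intermolecularly to give the triene F7. Ring-closing metathesis with the second-generation Grubbs catalyst (PhMe, 80 °C, high dilution) closes C1=C10, where the ten-membered ring enforces the Z geometry, and rejoins the route at 28.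

Step 20. Most likely to go wrong is intermolecular alkylation to oligomers, or failure to close because of transannular strain in a chain stiffened by the fused lactone and dioxolane. Fallback: from 22, HF·pyridine gives the C2,C3-diol F8 and CBr4/PPh3 the bis(allylic) dibromide F9. Reductive coupling of the two allylic bromides by zerovalent nickel (Ni(cod)2, DMF, high dilution) closes C2–C3 without any carbanion and rejoins the route at 28. Alkene geometry is at some risk in this coupling.

Step 21. Most likely to go wrong is hydride attack on the lactone if enolate formation is incomplete, ionisation of the allylic C6–O bond by palladium, or loss of alkene position through the π-allyl intermediate. Fallback: electron-transfer cleavage in place of the palladium hydride route. From 27, sodium amalgam Na(Hg) with Na2HPO4 in MeOH/THF at −20 °C cleaves the C–S bond and gives 28 directly (no new compound); protonation at the less substituted allyl terminus is expected to predominate.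

Step 25. Most likely to go wrong is that acid strong enough to open the hindered ketal also causes transannular cyclisation of the 1,5-diene or O9 to O8 acyl shift. Fallback: non-protic, base-buffered ketal opening. From 33, Et3SiOTf and 2,6-lutidine (CH2Cl2, −40 to 0 °C) should open the dioxolane to the 8-O-triethylsilyl 7-O-isopropenyl ether F10, and buffered HF·pyridine then frees both hydroxyls to give 34.

## Further compounds

F1 | step 6 | benzyl 2-O-bromoacetyl-3,4-O-isopropylidene-6-O-triethylsilyl-α-D-galactopyranoside | CC[Si](CC)(CC)OC[C@H]1O[C@H](OCc3ccccc3)[C@H](OC(=O)CBr)[C@H]2OC(C)(C)O[C@@H]12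
F2 | step 6 | benzyl 2-O-diazoacetyl-3,4-O-isopropylidene-6-O-triethylsilyl-α-D-galactopyranoside | CC[Si](CC)(CC)OC[C@H]1O[C@H](OCc3ccccc3)[C@H](OC(=O)C=[N+]=[N-])[C@H]2OC(C)(C)O[C@@H]12
F3 | step 6 | benzyl 3-C-(carboxymethyl)-3,4-O-isopropylidene-6-O-triethylsilyl-α-D-galactopyranoside 2-O-lactone | CC[Si](CC)(CC)OC[C@H]1O[C@H](OCc5ccccc5)[C@@H]3OC(=O)C[C@@]34OC(C)(C)O[C@@H]14
F4 | step 15 | isopropenyl compound (C10 methylene in place of the ketone oxygen of 17) | CC(C)(C)[Si](C)(C)OC/C(C)=C/[C@@H]1OC(=O)C(P(=O)(OCC)OCC)[C@@]12OC(C)(C)O[C@H]2[C@H](O[Si](C)(C)C(C)(C)C)C(C)=C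
F5 | step 15 | C3 allylic alcohol of F4 | OC/C(C)=C/[C@@H]1OC(=O)C(P(=O)(OCC)OCC)[C@@]12OC(C)(C)O[C@H]2[C@H](O[Si](C)(C)C(C)(C)C)C(C)=C
F6 | step 15 | C3 allylic bromide of F4 | BrC/C(C)=C/[C@@H]1OC(=O)C(P(=O)(OCC)OCC)[C@@]12OC(C)(C)O[C@H]2[C@H](O[Si](C)(C)C(C)(C)C)C(C)=C
F7 | step 15 | metathesis triene (C3 carries CH2–CH=CH2, C10 carries the isopropenyl group) | C=CCC/C(C)=C/[C@@H]1OC(=O)C(P(=O)(OCC)OCC)[C@@]12OC(C)(C)O[C@H]2[C@H](O[Si](C)(C)C(C)(C)C)C(C)=C
F8 | step 20 | C2,C3-diol (C3 silyl ether of 22 removed) | OC/C(C)=C/[C@@H]1OC(=O)C(P(=O)(OCC)OCC)[C@@]12OC(C)(C)O[C@H]2[C@H](O[Si](C)(C)C(C)(C)C)/C(C)=C\CO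
F9 | step 20 | C2,C3-bis(allylic) dibromide | BrC/C(C)=C/[C@@H]1OC(=O)C(P(=O)(OCC)OCC)[C@@]12OC(C)(C)O[C@H]2[C@H](O[Si](C)(C)C(C)(C)C)/C(C)=C\CBr
F0 | step 21 | none | none
F10 | step 25 | 8-O-triethylsilyl 7-O-(prop-1-en-2-yl) ether of the target | C3/C(C)=C/[C@@H]1OC(=O)C(=C)[C@]1(OC(C)=C)[C@@H](O[Si](CC)(CC)CC)[C@H](OC(=O)/C(C)=C\C)/C(C)=C\C3
A1 | alternative 1 | acyclic C6 aldehyde with terminal C4≡C5 alkyne, Z-C1=C10, 9-O-(2-naphthylmethyl), 7,8-O-di-tert-butylsilylene, C11(=CH2)CH2O-PMB | C#CCC/C=C(/C)[C@@H](OCc4ccc5ccccc5c4)[C@@H]3O[Si](C(C)(C)C)(C(C)(C)C)O[C@@]3(C=O)C(=C)COCc2ccc(OC)cc2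
A2 | alternative 1 | ten-membered allylic alcohol with free C6–OH and E-C4(Me)=C5 | O[C@H]1/C=C(\C)CC/C=C(/C)[C@@H](OCc4ccc5ccccc5c4)[C@@H]3O[Si](C(C)(C)C)(C(C)(C)C)O[C@]13C(=C)COCc2ccc(OC)cc2
A3 | alternative 2 | C9-keto cyclohexenone (C5=C10) with 6-O-PMB, 7,8-O-di-tert-butylsilylene and C7 N-methoxy-N-methylamide | COc1ccc(CO[C@H]2C=C(C)C(=O)[C@@H]3O[Si](C(C)(C)C)(C(C)(C)C)O[C@]23C(=O)N(C)OC)cc1
A4 | alternative 2 | 1-methylcyclobutene | CC1=CCC1
A5 | alternative 2 | cis,anti,cis photoadduct (cyclohexanone fused to a bicyclo[2.2.0]hexane) | COc1ccc(CO[C@H]2[C@@H]5[C@@]4(C)CC[C@H]4[C@]5(C)C(=O)[C@@H]3O[Si](C(C)(C)C)(C(C)(C)C)O[C@]23C(=O)N(C)OC)cc1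
A6 | alternative 3 | thirteen-membered ether: C9 ketone, O8–C13 allyl ether, C7=C11 triethylsilyl enol ether allyl ester (enol ether geometry open), 6-O-PMB | COc1ccc(CO[C@@H]2/C=C(\C)CC/C=C(/C)C(=O)COCC(C(=O)OCC=C)=C2O[Si](CC)(CC)CC)cc1
A7 | alternative 3 | ten-membered C8-hydroxy C9-ketone with the allyl 2-propenoate on C7 (C6 epimeric to the target) | COc1ccc(CO[C@@H]2/C=C(\C)CC/C=C(/C)C(=O)[C@H](O)[C@@]2(O[Si](CC)(CC)CC)C(=C)C(=O)OCC=C)cc1
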